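**Retrosynthetic overview**

1. The route rests on C8, the quaternary carbon shared by oxepane ring B (C5, C6, O, C7, C8, C9, C10) and the C/D bicyclo[3.2.1]octane. C8 sits between C9 and the ring D ketone carbon C15, so it is the central carbon of a C9/C15 1,3-diketone and can be alkylated by C7 carried as the chloromethyl ester of the C6 acid.
2. That step closes ring B as a seven-membered lactone (C7–C8). Its precursor comes from a Mukaiyama aldol/oxidation (C8–C9) between a ring A aldehyde and a regiodefined cyclopentanone enol silane.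
3. Ring A is made by Robinson-type annulation, then lipase resolution and a Still–Wittig shift that sets the C10 quaternary centre. Ring D comes from (1R,4S)-cis-4-acetoxycyclopent-2-en-1-ol, which supplies C13.
4. After the key step: Woodward cis-hydroxylation puts the 1,2-diol on the face of the C10 methyl; a SmI2 Barbier closure (C9–C11) and dehydration give ring C as the 9(11)-ene; the lactone is reduced to the lactol.
5. The C16 methyl (concave face) is set by exo-face hydrogenation of a 16-methylene ketone, and exo-face epoxidation of the 9(11)-ene comes last. Ring order: A, D, B, C, epoxide.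

Key step: step 17

**Remarks**

- Numbering follows the kaurane skeleton: ring A = C1–C5, C10 (gem-dimethyl at C4, methyl C20 at C10); ring B = C5, C6, O, C7, C8, C9, C10; ring C = C8, C9, C11, C12, C13, C14; ring D = C8, C14, C13, C16, C15. β is the face of ring A that carries C20, α the opposite face.
- Assumption: the lipase in step 3 acylates the (1S,4S)-alcohol faster, so the (1R,4R)-alcohol is the unreacted enantiomer; if the sense is opposite, the (1R,4R)-acetate is collected and cleaved with K2CO3 in methanol.
- Assumption: the hemiacetal carbon C6 equilibrates, and the configuration given for the target is taken to be the preferred one.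

**Route**

Step 1
Reactants: 1 tert-butyl acetoacetate; 2 mesityl oxide
Product: 5 rac-tert-butyl 2,6,6-trimethyl-4-oxocyclohex-2-ene-1-carboxylate, via Michael adduct 3 (not isolated), via ketol 4 (not isolated)
Conditions: KOt-Bu (0.2 equiv), t-BuOH, reflux
Reagents that add atoms: none
Why: Robinson-type annulation (Michael addition, aldol of the methyl ketone onto the acetoacetate carbonyl, dehydration), as in the dimedone and Hagemann-ester condensations, should give ring A with the C5 ester, C4 gem-dimethyl and C10 methyl in place.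

Step 2
Reactants: 5 rac-tert-butyl 2,6,6-trimethyl-4-oxocyclohex-2-ene-1-carboxylate
Product: 6 rac-tert-butyl (1R*,4R*)-4-hydroxy-2,6,6-trimethylcyclohex-2-ene-1-carboxylate (trans; the minor cis alcohol is removed by chromatography)
Conditions: NaBH4, CeCl3·7H2O, MeOH, −40 °C
Reagents that add atoms: none
Why: Luche 1,2-reduction; hydride should enter anti to the pseudoaxial C4 methyl, which lies opposite the pseudoaxial ester, so the C2 hydroxyl ends trans to the ester.

Step 3
Reactants: 6 rac-tert-butyl (1R*,4R*)-4-hydroxy-2,6,6-trimethylcyclohex-2-ene-1-carboxylate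
Product: 7 tert-butyl (1R,4R)-4-hydroxy-2,6,6-trimethylcyclohex-2-ene-1-carboxylate
Conditions: lipase from Burkholderia cepacia, vinyl acetate, t-BuOMe, 30 °C, run past half conversion
Reagents that add atoms: none
Why: Lipase-catalysed kinetic resolution of a secondary allylic alcohol by transesterification; the unreacted enantiomer should be obtained enantiopure once conversion passes one half.

Step 4
Reactants: 7 tert-butyl (1R,4R)-4-hydroxy-2,6,6-trimethylcyclohex-2-ene-1-carboxylate; 8 tributyl(iodomethyl)stannane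
Product: 9 tert-butyl (1R,4R)-2,6,6-trimethyl-4-[(tributylstannyl)methoxy]cyclohex-2-ene-1-carboxylate
Conditions: KH (1.05 equiv), THF, 0 °C; then 8, rt
Reagents that add atoms: none
Why: Williamson etherification of the potassium alkoxide; O–H deprotonation should be faster than removal of the hindered hydrogen α to the tert-butyl ester.

Step 5
Reactants: 9 tert-butyl (1R,4R)-2,6,6-trimethyl-4-[(tributylstannyl)methoxy]cyclohex-2-ene-1-carboxylate
Product: 11 tert-butyl (1R,2R)-2-(hydroxymethyl)-2,6,6-trimethylcyclohex-3-ene-1-carboxylate, via lithiomethyl ether 10 (not isolated)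
Conditions: n-BuLi, THF, −78 °C; then aq. NH4Cl
Reagents that add atoms: none
Why: Still–Wittig [2,3]-sigmatropic rearrangement; the suprafacial shift delivers C9 to C10 on the face that carried the C2 oxygen, which sets the C10 quaternary centre with C9 trans to the C5 ester and moves the alkene to C1=C2, and the tert-butyl ester should tolerate n-BuLi at −78 °C.

Step 6
Reactants: 11 tert-butyl (1R,2R)-2-(hydroxymethyl)-2,6,6-trimethylcyclohex-3-ene-1-carboxylate
Product: 12 tert-butyl (1R,2R)-2-formyl-2,6,6-trimethylcyclohex-3-ene-1-carboxylate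
Conditions: Dess–Martin periodinane, NaHCO3, CH2Cl2, rt
Reagents that add atoms: none
Why: Dess–Martin oxidation of a neopentyl primary alcohol; the aldehyde has no α-hydrogen, so nothing can epimerise.

Step 7
Reactants: 13 (1R,4S)-cis-4-acetoxycyclopent-2-en-1-ol; 14 dimethyl malonate
Product: 15 dimethyl 2-[(1S,4R)-4-hydroxycyclopent-2-en-1-yl]propanedioate
Conditions: NaH, THF; Pd(PPh3)4 (5 mol%), 50 °C
Reagents that add atoms: none
Why: Tsuji–Trost allylic alkylation; ionisation and attack both occur anti to palladium, so the malonate replaces the acetate with net retention, cis-1,4 to the hydroxyl, and fixes the future C13 centre.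

Step 8
Reactants: 15 dimethyl 2-[(1S,4R)-4-hydroxycyclopent-2-en-1-yl]propanedioate
Product: 16 methyl 2-[(1R,4R)-4-hydroxycyclopent-2-en-1-yl]acetate
Conditions: NaCl, DMSO, H2O, 150 °C
Reagents that add atoms: none
Why: Krapcho dealkoxycarbonylation of the malonate; any bridged lactone formed from the cis hydroxy ester would converge in step 9.

Step 9
Reactants: 16 methyl 2-[(1R,4R)-4-hydroxycyclopent-2-en-1-yl]acetate
Product: 17 (1R,4S)-4-(2-hydroxyethyl)cyclopent-2-en-1-ol
Conditions: LiAlH4, THF, 0 °C
Reagents that add atoms: none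
Why: Hydride reduction of the ester to the primary alcohol that becomes C11.

Step 10
Reactants: 17 (1R,4S)-4-(2-hydroxyethyl)cyclopent-2-en-1-ol
Product: 18 (4S)-4-(2-hydroxyethyl)cyclopent-2-en-1-one
Conditions: activated MnO2, CH2Cl2, rt
Reagents that add atoms: none
Why: MnO2 oxidises only the allylic alcohol, giving the 4-substituted cyclopentenone without touching the γ stereocentre.

Step 11
Reactants: 18 (4S)-4-(2-hydroxyethyl)cyclopent-2-en-1-one
Product: 19 (4R)-4-(2-chloroethyl)cyclopent-2-en-1-one
Conditions: PPh3, N-chlorosuccinimide, CH2Cl2, 0 °C to rt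
Reagents that add atoms: N-chlorosuccinimide, O=C1CCC(=O)N1Cl
Why: Appel-type chlorination of the primary alcohol; the chloride is a robust precursor of the later C11 iodide.

Step 12
Reactants: 19 (4R)-4-(2-chloroethyl)cyclopent-2-en-1-one
Product: 20 {[(4R)-4-(2-chloroethyl)cyclopent-1-en-1-yl]oxy}triethylsilane
Conditions: Et3SiH, RhCl(PPh3)3 (1 mol%), benzene, 50 °C
Reagents that add atoms: triethylsilane, CC[SiH](CC)CC
Why: Rhodium-catalysed 1,4-hydrosilylation of the enone gives the enol silane whose nucleophilic carbon is the future C8, a regiochemistry that deprotonation of a 3-substituted cyclopentanone would not secure.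

Step 13
Reactants: 12 tert-butyl (1R,2R)-2-formyl-2,6,6-trimethylcyclohex-3-ene-1-carboxylate; 20 {[(4R)-4-(2-chloroethyl)cyclopent-1-en-1-yl]oxy}triethylsilane
Product: 21 tert-butyl (1R,2R)-2-{[(4R)-4-(2-chloroethyl)-2-oxocyclopentyl](hydroxy)methyl}-2,6,6-trimethylcyclohex-3-ene-1-carboxylate (mixture at C8 and C9)
Conditions: BF3·OEt2, CH2Cl2, −78 °C; aq. NaHCO3
Reagents that add atoms: none
Why: Mukaiyama aldol addition to a non-enolisable neopentyl aldehyde forms C8–C9; the two new centres are removed in step 14.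

Step 14
Reactants: 21 aldol adduct
Product: 22 tert-butyl (1R,2R)-2-{[(4R)-4-(2-chloroethyl)-2-hydroxycyclopent-1-en-1-yl]carbonyl}-2,6,6-trimethylcyclohex-3-ene-1-carboxylate (C9/C15 diketone, enol form)
Conditions: Dess–Martin periodinane, CH2Cl2, rt
Reagents that add atoms: none
Why: Dess–Martin oxidation of a β-hydroxy ketone to the 1,3-diketone; C13 is β to the carbonyl and should not epimerise.

Step 15
Reactants: 22 diketone tert-butyl ester
Product: 23 (1R,2R)-2-{[(4R)-4-(2-chloroethyl)-2-hydroxycyclopent-1-en-1-yl]carbonyl}-2,6,6-trimethylcyclohex-3-ene-1-carboxylic acid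
Conditions: CF3CO2H, CH2Cl2, 0 °C to rt
Reagents that add atoms: none
Why: Acidolysis of the tert-butyl ester frees the hindered C6 acid without hydrolysis; diketone, alkene and alkyl chloride should be inert.

Step 16
Reactants: 23 diketone acid; 24 chloromethyl chlorosulfate
Product: 25 chloromethyl (1R,2R)-2-{[(4R)-4-(2-chloroethyl)-2-hydroxycyclopent-1-en-1-yl]carbonyl}-2,6,6-trimethylcyclohex-3-ene-1-carboxylate
Conditions: NaHCO3, Bu4NHSO4, CH2Cl2/H2O, 0 °C to rt
Reagents that add atoms: none
Why: Phase-transfer O-alkylation of the carboxylate with chloromethyl chlorosulfate, the standard chloromethyl ester synthesis; the acid is about four pKa units more acidic than the diketone, so bicarbonate should ionise only the acid.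

Step 17
Reactants: 25 chloromethyl ester of the diketone acid
Product: 27 keto lactone (5R,8R,10R,13R): ring A 1-ene; ring B lactone C5–C6(=O)–O–C7–C8–C9(=O)–C10; C8 spiro to the 13-(2-chloroethyl)cyclopentan-15-one; C6 and C20 β, C9 α; at C8 the C9 carbonyl cis and C7 trans to the C13 arm, via iodomethyl ester 26 (not isolated)
Conditions: K2CO3 (3 equiv), NaI (0.2 equiv), acetone, 2 mM (slow addition), 40 °C
Reagents that add atoms: none
Why: Proposed new method: catalytic iodide converts the chloromethyl ester into the iodomethyl ester 26, and the potassium enolate of the C9/C15 diketone attacks that O–CH2–I carbon through C8 in an SN2 step that makes C7–C8 and the C8 quaternary centre. The closest known reactions are the intermolecular C-alkylation of 1,3-dicarbonyl enolates by acyloxymethyl halides and the intramolecular alkylation of 2-acylcycloalkanones. Ring B closes as a seven-membered lactone in the 7-exo-tet mode, which needs the ester in its s-cis rotamer, hence high dilution and mild heating. C8 is controlled by C13: C7 should enter the enolate face of the cyclopentene away from the 2-chloroethyl arm, leaving the C9 acyl group cis to that arm as ring C later requires. The step needs C- over O-alkylation: attack through O15 would need a nine-membered ring, but attack through O9 would also close a seven-membered ring, so the soft iodide leaving group and the ion-paired potassium enolate in acetone are relied on to favour carbon. The primary chloride at C11 is far less reactive than the acyloxymethyl halide and should survive.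

Step 18
Reactants: 27 keto lactone
Product: 29 2β-acetoxy-1β-hydroxy keto lactone, via iodo acetate 28 (not isolated)
Conditions: I2 (1.05 equiv), AgOAc (2.2 equiv), AcOH, rt; then H2O, 90 °C
Reagents that add atoms: silver acetate, CC(=O)[O-].[Ag+]; water, O
Why: Woodward cis-hydroxylation; the iodonium ion forms on the α face (anti to the axial C10 and C4 methyls), acetate opens it trans-diaxially at C2 from the β face, the acetoxy group displaces the C1 iodide with silver assistance, and water opens the β-acetoxonium ion to the cis-diol monoacetate syn to C20, which direct osmylation would not give.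

Step 19
Reactants: 29 2β-acetoxy-1β-hydroxy keto lactone
Product: 30 1β,2β-diacetoxy keto lactone
Conditions: Ac2O, pyridine, DMAP (cat.), rt
Reagents that add atoms: acetic anhydride, CC(=O)OC(C)=O
Why: Acetylation of the equatorial C1 hydroxyl protects the diol for steps 20–23; any regioisomeric monoacetate from step 18 converges here.

Step 20
Reactants: 30 1β,2β-diacetoxy keto lactone
Product: 31 C15 ethylene ketal (1,3-dioxolane) of 30
Conditions: Me3SiOCH2CH2OSiMe3, Me3SiOTf (cat.), CH2Cl2, −78 to −20 °C
Reagents that add atoms: 1,2-bis(trimethylsilyloxy)ethane, C[Si](C)(C)OCCO[Si](C)(C)C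
Why: Aprotic silyl-triflate-catalysed ketalisation should take only the cyclopentanone carbonyl C15, since C9 lies between two quaternary carbons; C15 must be masked for steps 22 and 24.

Step 21
Reactants: 31 C15 ketal chloride
Product: 32 C15 ketal with C11 iodide (13-(2-iodoethyl))
Conditions: NaI, NaHCO3, 2-butanone, 80 °C
Reagents that add atoms: sodium iodide, [Na+].[I-]
Why: Finkelstein exchange of the primary chloride; the neopentyl C7–O carbon of the lactone is not attacked.

Step 22
Reactants: 32 C11 iodide
Product: 33 tetracyclic tertiary alcohol: C9–C11 bond and ring C formed, 9-hydroxy (drawn exo; its configuration is lost in step 23), 1β,2β-diacetate, lactone, C15 ketal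
Conditions: SmI2 (2.5 equiv), HMPA, THF, −78 to 0 °C; cold aq. NH4Cl
Reagents that add atoms: none
Why: SmI2 Barbier cyclisation; the organosamarium generated at C11 adds to the C9 carbonyl to close six-membered ring C, which is possible because C9 and the C13 arm are cis on ring D, and lactone, acetates and ketal are not reduced.

Step 23
Reactants: 33 tetracyclic tertiary alcohol
Product: 34 9(11)-ene (1β,2β-diacetate, lactone, C15 ketal)
Conditions: Martin sulfurane Ph2S[OC(CF3)2Ph]2, CH2Cl2, 0 °C to rt
Reagents that add atoms: none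
Why: Dehydration of the tertiary alcohol; only C11 carries β-hydrogens (C8 and C10 are quaternary), so the 9(11)-alkene is the only possible regioisomer, and the non-acidic reagent should avoid Wagner–Meerwein shifts.

Step 24
Reactants: 34 9(11)-ene
Product: 36 lactol 1β,2β-diol 15-ketone: C6 hemiacetal (ring B oxepane), free 1β,2β-diol, 9(11)-ene, via ketal triol 35 (not isolated)
Conditions: i-Bu2AlH (5 equiv), CH2Cl2, −78 °C; MeOH quench; then 1 M HCl, THF, rt
Reagents that add atoms: water, O
Why: Half-reduction of the lactone to the lactol at −78 °C, with the two acetates removed by the same hydride; the acidic work-up hydrolyses the dioxolane, and no C9 hydroxyl is left that could capture the C6 aldehyde as a five-membered hemiacetal.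

Step 25
Reactants: 36 lactol diol ketone
Product: 37 6-O-methyl acetal (mixture at C6) of 36
Conditions: PPTS, MeOH, rt
Reagents that add atoms: methanol, CO
Why: Fischer-type acetalisation of the hemiacetal; the hindered C15 ketone should not ketalise, and the acetal protects C6/C7–O against the base of step 26 (no retro-aldol loss of C7).

Step 26
Reactants: 37 methyl acetal diol ketone
Product: 39 16-methylene-15-ketone (methyl acetal, 1β,2β-diol, 9(11)-ene), via Mannich base 38 (not isolated)
Conditions: LiN(SiMe3)2 (3.5 equiv), THF, −78 °C; Me2N=CH2 I (Eschenmoser's salt), −78 °C to rt; then MeI, rt; then aq. NaHCO3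
Reagents that add atoms: N,N-dimethylmethyleneiminium iodide, C=[N+](C)C.[I-]
Why: Mannich α-methylenation; C16 is the only enolisable position of the C15 ketone, and quaternisation followed by E1cB elimination gives the exocyclic enone.

Step 27
Reactants: 39 16-methylene-15-ketone diol
Product: 40 1β,2β-diacetate of 39
Conditions: Ac2O, DMAP, Et3N, CH2Cl2, rt to 40 °C
Reagents that add atoms: acetic anhydride, CC(=O)OC(C)=O
Why: DMAP-catalysed acetylation; the axial C2 hydroxyl, flanked by two syn-axial methyls, needs the forcing conditions, so it is done before the epimerisable C16 centre exists.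

Step 28
Reactants: 40 diacetate enone
Product: 41 (16R)-16-methyl-15-ketone (methyl on the concave face of ring D, syn to the C11–C12 bridge)
Conditions: H2 (1 atm), RhCl(PPh3)3 (10 mol%), benzene, rt
Reagents that add atoms: none
Why: Homogeneous hydrogenation of the 1,1-disubstituted enone alkene; hydrogen is delivered from the convex exo face of ring D, which places C17 on the concave face as in the target, and the hindered 9(11)-alkene should be inert.

Step 29
Reactants: 41 16-methyl ketone methyl acetal
Product: 42 lactol: C6 hemiacetal, 1β,2β-diacetate, (16R)-methyl-15-ketone, 9(11)-ene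
Conditions: AcOH/THF/H2O (3:1:1), 40 °C
Reagents that add atoms: water, O
Why: Mild acid hydrolysis of the mixed cyclic acetal to the hemiacetal; acetates and alkene survive and C16 should not enolise under these conditions.

Step 30
Reactants: 42 lactol 9(11)-ene
Product: 43 CNP0210140.1 (target)
Conditions: dimethyldioxirane, acetone, 0 °C
Reagents that add atoms: dimethyldioxirane, CC1(C)OO1
Why: Neutral epoxidation of the only remaining alkene from the exo face of the bicyclo[3.2.1]octene, anti to the C15–C16 bridge and its endo methyl, should give the 9,11-epoxide with the required configuration.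

**Compound list**

1 | tert-butyl acetoacetate | CC(=O)CC(=O)OC(C)(C)C | starting material
2 | mesityl oxide | CC(C)=CC(C)=O | starting material
3 | Michael adduct, tert-butyl 2-acetyl-3,3-dimethyl-5-oxohexanoate (racemic) | CC(=O)C(C(=O)OC(C)(C)C)C(C)(C)CC(C)=O | intermediate (not isolated)
4 | ketol, tert-butyl 2-hydroxy-2,6,6-trimethyl-4-oxocyclohexane-1-carboxylate (stereoisomer mixture) | CC1(O)CC(=O)CC(C)(C)C1C(=O)OC(C)(C)C | intermediate (not isolated)
5 | rac-tert-butyl 2,6,6-trimethyl-4-oxocyclohex-2-ene-1-carboxylate | CC1=CC(=O)CC(C)(C)C1C(=O)OC(C)(C)C | intermediate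
6 | rac-tert-butyl (1R*,4R*)-4-hydroxy-2,6,6-trimethylcyclohex-2-ene-1-carboxylate | CC1=C[C@H](O)CC(C)(C)[C@H]1C(=O)OC(C)(C)C.CC1=C[C@@H](O)CC(C)(C)[C@@H]1C(=O)OC(C)(C)C | intermediate
7 | tert-butyl (1R,4R)-4-hydroxy-2,6,6-trimethylcyclohex-2-ene-1-carboxylate | CC1=C[C@H](O)CC(C)(C)[C@H]1C(=O)OC(C)(C)C | intermediate
8 | tributyl(iodomethyl)stannane | CCCC[Sn](CCCC)(CCCC)CI | starting material
9 | tert-butyl (1R,4R)-2,6,6-trimethyl-4-[(tributylstannyl)methoxy]cyclohex-2-ene-1-carboxylate | CC1=C[C@H](OC[Sn](CCCC)(CCCC)CCCC)CC(C)(C)[C@H]1C(=O)OC(C)(C)C | intermediate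
10 | lithiomethyl ether, tert-butyl (1R,4R)-4-(lithiomethoxy)-2,6,6-trimethylcyclohex-2-ene-1-carboxylate | CC1=C[C@H](OC[Li])CC(C)(C)[C@H]1C(=O)OC(C)(C)C | intermediate (not isolated)
11 | tert-butyl (1R,2R)-2-(hydroxymethyl)-2,6,6-trimethylcyclohex-3-ene-1-carboxylate | OC[C@]1(C)C=CCC(C)(C)[C@H]1C(=O)OC(C)(C)C | intermediate
12 | tert-butyl (1R,2R)-2-formyl-2,6,6-trimethylcyclohex-3-ene-1-carboxylate | O=C[C@]1(C)C=CCC(C)(C)[C@H]1C(=O)OC(C)(C)C | intermediate
13 | (1R,4S)-cis-4-acetoxycyclopent-2-en-1-ol | O[C@H]1C=C[C@@H](OC(C)=O)C1 | starting material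
14 | dimethyl malonate | COC(=O)CC(=O)OC | starting material
15 | dimethyl 2-[(1S,4R)-4-hydroxycyclopent-2-en-1-yl]propanedioate | O[C@H]1C=C[C@@H](C(C(=O)OC)C(=O)OC)C1 | intermediate
16 | methyl 2-[(1R,4R)-4-hydroxycyclopent-2-en-1-yl]acetate | O[C@H]1C=C[C@@H](CC(=O)OC)C1 | intermediate
17 | (1R,4S)-4-(2-hydroxyethyl)cyclopent-2-en-1-ol | O[C@H]1C=C[C@@H](CCO)C1 | intermediate
18 | (4S)-4-(2-hydroxyethyl)cyclopent-2-en-1-one | O=C1C=C[C@@H](CCO)C1 | intermediate
19 | (4R)-4-(2-chloroethyl)cyclopent-2-en-1-one | O=C1C=C[C@@H](CCCl)C1 | intermediate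
20 | {[(4R)-4-(2-chloroethyl)cyclopent-1-en-1-yl]oxy}triethylsilane | CC[Si](CC)(CC)OC1=CC[C@@H](CCCl)C1 | intermediate
21 | aldol adduct, tert-butyl (1R,2R)-2-{[(4R)-4-(2-chloroethyl)-2-oxocyclopentyl](hydroxy)methyl}-2,6,6-trimethylcyclohex-3-ene-1-carboxylate (mixture at C8, C9) | OC([C@]1(C)C=CCC(C)(C)[C@H]1C(=O)OC(C)(C)C)C2C(=O)C[C@H](CCCl)C2 | intermediate
22 | tert-butyl (1R,2R)-2-{[(4R)-4-(2-chloroethyl)-2-hydroxycyclopent-1-en-1-yl]carbonyl}-2,6,6-trimethylcyclohex-3-ene-1-carboxylate | O=C([C@]1(C)C=CCC(C)(C)[C@H]1C(=O)OC(C)(C)C)C2=C(O)C[C@H](CCCl)C2 | intermediate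
23 | (1R,2R)-2-{[(4R)-4-(2-chloroethyl)-2-hydroxycyclopent-1-en-1-yl]carbonyl}-2,6,6-trimethylcyclohex-3-ene-1-carboxylic acid | O=C([C@]1(C)C=CCC(C)(C)[C@H]1C(=O)O)C2=C(O)C[C@H](CCCl)C2 | intermediate
24 | chloromethyl chlorosulfate | ClCOS(Cl)(=O)=O | starting material
25 | chloromethyl (1R,2R)-2-{[(4R)-4-(2-chloroethyl)-2-hydroxycyclopent-1-en-1-yl]carbonyl}-2,6,6-trimethylcyclohex-3-ene-1-carboxylate (key-step precursor) | O=C([C@]1(C)C=CCC(C)(C)[C@H]1C(=O)OCCl)C2=C(O)C[C@H](CCCl)C2 | intermediate
26 | iodomethyl ester corresponding to 25 | O=C([C@]1(C)C=CCC(C)(C)[C@H]1C(=O)OCI)C2=C(O)C[C@H](CCCl)C2 | intermediate (not isolated)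
27 | keto lactone (5R,8R,10R,13R): ring A 1-ene, ring B lactone, C9 ketone, spiro 13-(2-chloroethyl)cyclopentan-15-one (key-step product) | C1CC(C)(C)[C@H]2C(=O)OC[C@@]3(C[C@@H](CCCl)CC3=O)C(=O)[C@]2(C)C=1 | intermediate
28 | iodo acetate: 1α-iodo-2β-acetoxy derivative of 27 | CC(=O)O[C@H]1CC(C)(C)[C@H]2C(=O)OC[C@@]3(C[C@@H](CCCl)CC3=O)C(=O)[C@]2(C)[C@@H]1I | intermediate (not isolated)
29 | 2β-acetoxy-1β-hydroxy keto lactone | CC(=O)O[C@H]1CC(C)(C)[C@H]2C(=O)OC[C@@]3(C[C@@H](CCCl)CC3=O)C(=O)[C@]2(C)[C@H]1O | intermediate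
30 | 1β,2β-diacetoxy keto lactone | CC(=O)O[C@H]1CC(C)(C)[C@H]2C(=O)OC[C@@]3(C[C@@H](CCCl)CC3=O)C(=O)[C@]2(C)[C@H]1OC(C)=O | intermediate
31 | C15 ethylene ketal of 30 | CC(=O)O[C@H]1CC(C)(C)[C@H]2C(=O)OC[C@@]3(C[C@@H](CCCl)CC34OCCO4)C(=O)[C@]2(C)[C@H]1OC(C)=O | intermediate
32 | C11 iodide (13-(2-iodoethyl)) C15 ketal | CC(=O)O[C@H]1CC(C)(C)[C@H]2C(=O)OC[C@@]3(C[C@@H](CCI)CC34OCCO4)C(=O)[C@]2(C)[C@H]1OC(C)=O | intermediate
33 | tetracyclic 9-hydroxy compound (ring C closed; diacetate, lactone, C15 ketal) | CC(=O)O[C@H]1CC(C)(C)[C@H]2C(=O)OC[C@@]34C[C@@H](CC[C@]3(O)[C@]2(C)[C@H]1OC(C)=O)CC45OCCO5 | intermediate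
34 | 9(11)-ene (diacetate, lactone, C15 ketal) | CC(=O)O[C@H]1CC(C)(C)[C@H]2C(=O)OC[C@@]34C[C@@H](CC=C3[C@]2(C)[C@H]1OC(C)=O)CC45OCCO5 | intermediate
35 | ketal triol: C6 lactol, 1β,2β-diol, C15 ketal, 9(11)-ene | O[C@H]1CC(C)(C)[C@H]2C(O)OC[C@@]34C[C@@H](CC=C3[C@]2(C)[C@H]1O)CC45OCCO5 | intermediate (not isolated)
36 | lactol 1β,2β-diol 15-ketone 9(11)-ene (C6 epimers) | O[C@H]1CC(C)(C)[C@H]2C(O)OC[C@@]34C[C@@H](CC=C3[C@]2(C)[C@H]1O)CC4=O | intermediate
37 | 6-O-methyl acetal of 36 (C6 epimers) | O[C@H]1CC(C)(C)[C@H]2C(OC)OC[C@@]34C[C@@H](CC=C3[C@]2(C)[C@H]1O)CC4=O | intermediate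
38 | Mannich base: 16-(dimethylaminomethyl) derivative of 37 | O[C@H]1CC(C)(C)[C@H]2C(OC)OC[C@@]34C[C@@H](CC=C3[C@]2(C)[C@H]1O)C(CN(C)C)C4=O | intermediate (not isolated)
39 | 16-methylene-15-ketone (methyl acetal, 1β,2β-diol) | O[C@H]1CC(C)(C)[C@H]2C(OC)OC[C@@]34C[C@@H](CC=C3[C@]2(C)[C@H]1O)C(=C)C4=O | intermediate
40 | 1β,2β-diacetate of 39 | CC(=O)O[C@H]1CC(C)(C)[C@H]2C(OC)OC[C@@]34C[C@@H](CC=C3[C@]2(C)[C@H]1OC(C)=O)C(=C)C4=O | intermediate
41 | (16R)-16-methyl-15-ketone (methyl acetal, diacetate, 9(11)-ene) | CC(=O)O[C@H]1CC(C)(C)[C@H]2C(OC)OC[C@@]34C[C@@H](CC=C3[C@]2(C)[C@H]1OC(C)=O)[C@@H](C)C4=O | intermediate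
42 | lactol 9(11)-ene (diacetate, 16-methyl-15-ketone) | CC(=O)O[C@H]1CC(C)(C)[C@H]2[C@H](O)OC[C@@]34C[C@@H](CC=C3[C@]2(C)[C@H]1OC(C)=O)[C@@H](C)C4=O | intermediate
43 | CNP0210140.1 | CC(=O)O[C@H]1CC(C)(C)[C@H]2[C@H](O)OC[C@@]34C[C@@H](C[C@H]5O[C@]53[C@]2(C)[C@H]1OC(C)=O)[C@@H](C)C4=O | target

**Step count**

Total: 30 steps. Longest linear sequence: 24 steps (steps 1–6, then 13–30; the branch through steps 7–12 is equally long).

**Steps most likely to fail**

Step 17 (Proposed new method). The enolate may alkylate through the C9 oxygen, which also closes a seven-membered ring. C7 may enter the face syn to the C13 arm and give the C8 epimer that cannot close ring C. Closure may be slow because the ester must reach its s-cis rotamer, letting intermolecular alkylation take over. Adventitious hydroxide may cleave the non-enolisable 1,3-diketone product by a retro-Claisen reaction. The fallback uses known chemistry and sets out from 23: aldol hydroxymethylation at C8 with aqueous formaldehyde and KHCO3 in THF at 0 °C should give the hydroxymethyl diketone acid F1, with the CH2OH group entering anti to the arm. Shiina lactonisation (2-methyl-6-nitrobenzoic anhydride, DMAP, CH2Cl2, high dilution) then closes ring B through the C6 acyl carbon instead of C7, and the route is rejoined at 27.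

Step 18. Acetate has to open the α-iodonium ion at C2 from the β face, between two syn-axial methyls. Opening of the minor β-iodonium ion, or silver-assisted ionisation at the neopentyl C1 with a 1,2-shift, would give the α-diol series or rearranged material. The fallback sets out from 27 and reaches the β-diol by two hydride deliveries from the open α face. Ketalisation as in step 20 gives the ketal alkene F2. OsO4 (cat.) with N-methylmorpholine N-oxide gives the 1α,2α-diol F3. Swern oxidation gives the 1,2-dione F4. NaBH4 in MeOH at −40 °C gives the 1β,2β-diol F5, and Ac2O/DMAP returns to the route at 31.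

Step 22. The organosamarium at C11 may be protonated before it adds to the very hindered C9 carbonyl, leaving an ethyl arm. The samarium alkoxide formed may also attack the C6 lactone carbonyl and translactonise. The fallback sets out from 32 and makes the C9–C11 bond by ketyl coupling. Kornblum oxidation (DMSO, NaHCO3, 90 °C) gives the aldehyde F6. SmI2 with t-BuOH in THF couples the aldehyde ketyl with the C9 ketone to give the cis-9,11-diol F7. 1,1'-Thiocarbonyldiimidazole in hot toluene gives the cyclic thiocarbonate F8, and Corey–Winter elimination with P(OMe)3 at reflux returns to the route at 34.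

**Further compounds**

F1 | step 17 | hydroxymethyl diketone acid (C8 CH2OH anti to the C13 arm) | C1CC(C)(C)[C@@H](C(=O)O)[C@@](C)(C=1)C(=O)[C@@]2(CO)C[C@@H](CCCl)CC2=O
F2 | step 18 | ketal alkene (C15 ethylene ketal of 27) | C1CC(C)(C)[C@H]2C(=O)OC[C@@]3(C[C@@H](CCCl)CC34OCCO4)C(=O)[C@]2(C)C=1
F3 | step 18 | 1α,2α-diol of F2 | O[C@@H]1CC(C)(C)[C@H]2C(=O)OC[C@@]3(C[C@@H](CCCl)CC34OCCO4)C(=O)[C@]2(C)[C@@H]1O
F4 | step 18 | 1,2-dione of F2 | O=C1CC(C)(C)[C@H]2C(=O)OC[C@@]3(C[C@@H](CCCl)CC34OCCO4)C(=O)[C@]2(C)C1=O
F5 | step 18 | 1β,2β-diol of F2 | O[C@H]1CC(C)(C)[C@H]2C(=O)OC[C@@]3(C[C@@H](CCCl)CC34OCCO4)C(=O)[C@]2(C)[C@H]1O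
F6 | step 22 | C11 aldehyde (13-(2-oxoethyl)) corresponding to 32 | CC(=O)O[C@H]1CC(C)(C)[C@H]2C(=O)OC[C@@]3(C[C@@H](CC=O)CC34OCCO4)C(=O)[C@]2(C)[C@H]1OC(C)=O
F7 | step 22 | cis-9,11-diol (ring C closed) | CC(=O)O[C@H]1CC(C)(C)[C@H]2C(=O)OC[C@@]34C[C@@H](CC(O)C3(O)[C@]2(C)[C@H]1OC(C)=O)CC45OCCO5
F8 | step 22 | cyclic 9,11-thiocarbonate of F7 | CC(=O)O[C@H]1CC(C)(C)[C@H]2C(=O)OC[C@@]34C[C@@H](CC6OC(=S)OC36[C@]2(C)[C@H]1OC(C)=O)CC45OCCO5
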